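## Structural features

The target has a thymol-type C10 skeleton: arene C1–C6, C7 on C1, and C8 on C4 with its two arms C9 and C10. C7 is a formyl group, O3 carries an isobutyryl group, and C8, C9 and O8 form a 2,2-disubstituted oxirane. The second arm, C10H2–O10, is esterified by (E)-cinnamic acid. The oxirane is joined to the arene by the C4–C8 bond, para to the formyl group and ortho to the aryl ester.

C8 is the only stereocentre (S). It is fully substituted, benzylic and oxygen-bearing, and no neighbouring stereocentre can relay information to it. C9 and C10 are both CH2–O groups that differ only in what their oxygen is bound to. Removing the cinnamoyl group and opening O8–C9 hydrolytically gives a 2-arylglycerol with a mirror plane through C4, C8 and O8. The key step exploits this latent symmetry of the C9/C8/C10 unit.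

The fragile groups are:
- the tertiary benzylic oxirane (acid, Lewis acid, nucleophiles at C9);
- the aryl isobutyrate, an activated ester that alkoxides, amines and metal alkoxides cleave and that can shift to a nearby hydroxyl group;
- the aldehyde (peracids, ylides, organometallics);
- the cinnamate (Michael acceptor, reducible).

A free phenol ortho to the oxirane would push the C8–O8 bond open towards an o-quinone methide, so O3 must be acylated before the oxirane exists. The real difficulty is twofold. The absolute configuration at C8 corresponds, on the alkene route, to face selection on a 1,1-disubstituted olefin. In addition, four oxygen functions (O3, O8, O9, O10) must be sorted into three different fates without protecting-group traffic.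

## Logic of the disconnections

**11 ⇒ 9.** The O8–C9 bond of the oxirane is cut, which leads to a primary/tertiary 1,2-diol. The C8–O8 bond stays intact in the forward step, so the configuration of 9 is carried into 11 unchanged. The strained, acid-labile ring then appears only in the last operation. The forward step must activate O9 selectively, and no long-lived tertiary alkoxide may sit next to the aryl ester.

**9 ⇒ 8.** The O3–C(=O) bond of the isobutyrate is cut. The phenol is the only acidic OH, so weak base with an anhydride selects it by itself. Cutting here also keeps an activated aryl ester away from the enzyme of the preceding step. The forward step must distinguish phenol from primary alcohol and must be mild enough that the cinnamoyl group does not move between O10, O8 and O9.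

**8 ⇒ 6 + 7 (key).** The O10–C(=O) bond of the cinnamate is cut. This removes the only difference between C9 and C10, so the precursor 6 is achiral and fully unprotected. In one sentence: a lipase transfers the cinnamoyl group of 7 to one of the two enantiotopic CH2OH arms of achiral 6. The gain is the loss of the only stereocentre and of one of the two ester appendages in a single cut. The forward step must select the pro-S arm, acylate only once, and ignore the phenol, the tertiary OH and the aldehyde.

**6 ⇒ 5.** The C–O bonds of two acetals (at C7, and across O9/O10) are restored. Both are cleaved by the same aqueous acid, so unmasking costs one step. It takes place before any ester or the oxirane is present.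

**5 ⇒ 2 + 3.** The C4–C8 bond is cut. This splits the molecule into its arene and its symmetric C3 unit, and it forms the fully substituted carbon by a simple carbonyl addition. The forward step needs an aryl nucleophile that tolerates the phenoxide and an enolisable ketone.

**2 ⇒ 1.** The dioxolane at C7 is removed, which leads to a commercial bromohydroxybenzaldehyde with the correct 1,3,4-pattern.

## Other disconnections considered

Alternative 1: This is the first that comes to mind. Both C–O bonds of the oxirane (C8–O8, C9–O8) are cut back to the olefin. The forward key step is Sharpless asymmetric epoxidation of allylic alcohol A1 to epoxy alcohol A2, followed by cinnamoylation.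
- A1 is a 2-aryl, 1,1-disubstituted allylic alcohol, the class in which face selection is least secure. Its ortho substituent also twists the aryl group out of conjugation.
- A2 is a tertiary benzylic epoxy alcohol that titanium alkoxides can open at C9 or ionise at C8.
- Ti(OiPr)4 is a transesterification catalyst, and in A1 the activated aryl isobutyrate lies within reach of the titanium-bound allylic alkoxide.
- The cinnamate needs a separate step, and A1 itself needs a cross-coupling plus protecting-group handling. The route is therefore not shorter.

Alternative 2: The same latent symmetry is used, but C9 and C10 are traced back to the two CH2 groups of an oxetane. The forward key step is enantioselective opening of 3-aryloxetan-3-ol A3 with TMSBr under chiral hydrogen-bond-donor (squaramide) catalysis, which gives bromohydrin A4. Acylation of O10 and closure of O8 onto C9 follow, a formal oxetane-to-oxirane ring contraction.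
- TMSBr and the HBr it carries would meet a free aldehyde (an acetal would not survive) and a tertiary benzylic OH in A3.
- The cinnamate is not installed in the stereodefining step, so at least one more step is needed.
- Closure of A4 requires a true alkoxide next to the aryl ester. From that alkoxide, acyl shift to O8 and 5-exo closure of the freed phenoxide onto C9 compete.

Alternative 3: C8–C9 and C9–O8 are cut. The forward key step is catalytic asymmetric Corey–Chaykovsky methylene transfer to α-cinnamoyloxy ketone A5.
- The formyl group of A5 is more electrophilic than its ortho-substituted ketone. It would have to be masked and then unmasked by acid in the presence of the oxirane.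
- The basic ylide would attack the aryl ester and enolise the α-acyloxy ketone.
- Sulfoxonium ylides cyclopropanate cinnamates.
- The asymmetric variants rely on an aryl/methyl size difference, which the CH2O-cinnamoyl group erodes.

Key step: step 4

Assumption: the sense in which a lipase selects between the arms of a 2-arylglycerol cannot be derived from the structure alone, so the route assumes that the usual lipase panel contains an enzyme that acylates the pro-S arm, and Burkholderia cepacia lipase is written as first choice.

## Steps

Step 1
Reactants: 1 4-bromo-3-hydroxybenzaldehyde
Product: 2 2-bromo-5-(1,3-dioxolan-2-yl)phenol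
Conditions: HOCH2CH2OH (3 equiv), p-TsOH·H2O (cat.), toluene, reflux, Dean–Stark
Reagents that add atoms: ethylene glycol, OCCO
Why: Acid-catalysed acetalisation with azeotropic removal of water; the phenol and the aryl bromide are inert, and the dioxolane shields C7 from the organolithium of step 2.

Step 2
Reactants: 2 2-bromo-5-(1,3-dioxolan-2-yl)phenol; 3 2,2-dimethyl-1,3-dioxan-5-one
Product: 5 5-[4-(1,3-dioxolan-2-yl)-2-hydroxyphenyl]-2,2-dimethyl-1,3-dioxan-5-ol, via dilithio species 4 (not isolated)
Conditions: n-BuLi (2.2 equiv), THF, −78 → −20 °C; 3 (1.2 equiv), −78 → 0 °C; aq NH4Cl
Reagents that add atoms: n-butyllithium, [Li]CCCC (lithium of 4 only; nothing of it remains in 5)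
Why: Deprotonation of the phenol followed by bromine–lithium exchange gives the known type of o-lithiophenoxide dianion, which undergoes 1,2-addition to the ketone and forms C4–C8; the product keeps a mirror plane, so no stereochemistry arises, and both acetals are stable to base.

Step 3
Reactants: 5 5-[4-(1,3-dioxolan-2-yl)-2-hydroxyphenyl]-2,2-dimethyl-1,3-dioxan-5-ol
Product: 6 3-hydroxy-4-(1,2,3-trihydroxypropan-2-yl)benzaldehyde
Conditions: sulfonic acid ion-exchange resin (H+ form, cat.), THF–H2O 4:1, 40 °C; filter, concentrate
Reagents that add atoms: water, O
Why: One acid-catalysed hydrolysis removes acetonide and dioxolane together; ionisation at C8 is disfavoured by the two β-oxygens and by the para formyl group being released, and the resin lets the polar tetraol be isolated by filtration and evaporation.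

Step 4
Reactants: 6 3-hydroxy-4-(1,2,3-trihydroxypropan-2-yl)benzaldehyde; 7 vinyl (E)-3-phenylprop-2-enoate (vinyl cinnamate)
Product: 8 (2S)-2-(4-formyl-2-hydroxyphenyl)-2,3-dihydroxypropyl (E)-3-phenylprop-2-enoate
Conditions: immobilised Burkholderia cepacia lipase, 7 (1.5 equiv), tert-amyl alcohol–MTBE, 4 Å MS, 30 °C; stop at consumption of 6, filter
Reagents that add atoms: none
Why: This is a lipase-catalysed (serine hydrolase, EC 3.1.1.3) enantiotopic-group-selective transesterification of a prochiral 2-substituted glycerol, a known reaction type, run here with the acyl group that the target needs. The serine of the Ser–His–Asp triad is cinnamoylated by 7, and the vinyl alcohol set free tautomerises, so the transfer is irreversible; one CH2OH of 6 then attacks the acyl-enzyme under general-base catalysis by histidine, with the oxyanion hole holding the tetrahedral intermediate. No ring is closed. C8 becomes stereogenic only because its arms become different, and the controlling element is the chiral alcohol-binding site, which must place the large flat aryl group and the small O8–H in pockets of very different size so that only the pro-S arm reaches the acyl-serine. The chemoselectivity needed is primary OH over phenol, tertiary OH and aldehyde: a phenol is a poor acceptor because its ester would itself be an acyl donor, the tertiary OH cannot reach the catalytic serine, and the aldehyde is not a substrate. Mono-acylation is secured because a second acylation of the major enantiomer must use the disfavoured arm, whereas the minor enantiomer still offers the favoured arm and is consumed faster, so the enantiomeric purity of 8 should rise with conversion. The conjugated cinnamoyl carbonyl is a poor electrophile, which slows the O10→O9 acyl shift, the only pathway that could racemise 8.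

Step 5
Reactants: 8 (2S)-2-(4-formyl-2-hydroxyphenyl)-2,3-dihydroxypropyl (E)-3-phenylprop-2-enoate
Product: 9 (2S)-2-[4-formyl-2-(2-methylpropanoyloxy)phenyl]-2,3-dihydroxypropyl (E)-3-phenylprop-2-enoate
Conditions: (i-PrCO)2O (1.05 equiv), Et3N (1.1 equiv), CH2Cl2, −20 → 0 °C, no DMAP; pH 7 buffer
Reagents that add atoms: isobutyric anhydride, CC(C)C(=O)OC(=O)C(C)C
Why: Chemoselective O-acylation of the phenol through its ammonium phenoxide ion pair; without a nucleophilic catalyst the hindered anhydride reacts far more slowly with the neutral primary and tertiary OH groups. The weak base and low temperature should keep the cinnamoyl group in place, so C8 stays (S).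

Step 6
Reactants: 9 (2S)-2-[4-formyl-2-(2-methylpropanoyloxy)phenyl]-2,3-dihydroxypropyl (E)-3-phenylprop-2-enoate
Product: 11 [(2S)-2-[4-formyl-2-(2-methylpropanoyloxy)phenyl]oxiran-2-yl]methyl (E)-3-phenylprop-2-enoate (target), via dioxaphospholane 10 (not isolated)
Conditions: PPh3 (1.5 equiv), DIAD (1.5 equiv, slow addition), toluene, 0 → 50 °C; chromatography on Et3N-deactivated silica
Reagents that add atoms: triphenylphosphine, c1ccc(cc1)P(c1ccccc1)c1ccccc1 (in 10 only; nothing of it remains in 11)
Why: Mitsunobu-type cyclodehydration of a vicinal diol: the diol and the PPh3–DIAD adduct give phosphorane 10, which opens to the primary oxyphosphonium/tertiary alkoxide ion pair and collapses by 3-exo-tet attack of O8 on C9 with loss of Ph3P=O. The C8–O8 bond is not touched, so the configuration is retained (S in 9 and in 11). The medium is neutral and the leaving group extremely good, so no long-lived alkoxide sits beside the aryl isobutyrate, and the aldehyde and cinnamate are not addressed.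

## Compound list

1 | 4-bromo-3-hydroxybenzaldehyde | O=Cc1ccc(Br)c(O)c1 | starting material
2 | 2-bromo-5-(1,3-dioxolan-2-yl)phenol | Oc1cc(C2OCCO2)ccc1Br | intermediate
3 | 2,2-dimethyl-1,3-dioxan-5-one | CC1(C)OCC(=O)CO1 | starting material
4 | lithium 5-(1,3-dioxolan-2-yl)-2-lithiophenoxide (not isolated) | [Li]Oc1cc(C2OCCO2)ccc1[Li] | intermediate
5 | 5-[4-(1,3-dioxolan-2-yl)-2-hydroxyphenyl]-2,2-dimethyl-1,3-dioxan-5-ol | Oc1cc(C2OCCO2)ccc1C1(O)COC(C)(C)OC1 | intermediate
6 | 3-hydroxy-4-(1,2,3-trihydroxypropan-2-yl)benzaldehyde | Oc1cc(C=O)ccc1C(O)(CO)CO | intermediate
7 | vinyl (E)-3-phenylprop-2-enoate | C=COC(=O)/C=C/c1ccccc1 | starting material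
8 | (2S)-2-(4-formyl-2-hydroxyphenyl)-2,3-dihydroxypropyl (E)-3-phenylprop-2-enoate | Oc1cc(C=O)ccc1[C@@](O)(COC(=O)/C=C/c2ccccc2)CO | intermediate
9 | (2S)-2-[4-formyl-2-(2-methylpropanoyloxy)phenyl]-2,3-dihydroxypropyl (E)-3-phenylprop-2-enoate | CC(C)C(=O)Oc1cc(C=O)ccc1[C@@](O)(COC(=O)/C=C/c2ccccc2)CO | intermediate
10 | [(4R)-4-[4-formyl-2-(2-methylpropanoyloxy)phenyl]-2,2,2-triphenyl-1,3,2λ5-dioxaphospholan-4-yl]methyl (E)-3-phenylprop-2-enoate (not isolated; same spatial arrangement as 9, descriptor changes by CIP priority only) | CC(C)C(=O)Oc1cc(C=O)ccc1[C@@]1(COC(=O)/C=C/c2ccccc2)COP(c2ccccc2)(c2ccccc2)(c2ccccc2)O1 | intermediate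
11 | [(2S)-2-[4-formyl-2-(2-methylpropanoyloxy)phenyl]oxiran-2-yl]methyl (E)-3-phenylprop-2-enoate | CC(C)C(=O)Oc1cc(C=O)ccc1[C@@]1(COC(=O)/C=C/c2ccccc2)CO1 | target

## Step count and least certain steps

Total step count: 6. Longest linear sequence: 6 (1 → 2 → 5 → 6 → 8 → 9 → 11).

**Step 4 (key step).**
- What may go wrong: discrimination between the two arms may be insufficient or of the wrong sense, because the groups the enzyme must tell apart (aryl against OH) sit on C8, one atom away from the reacting CH2OH. Formation of the acyl-enzyme from a conjugated donor may also be slow. Long contact times would then give the O10→O9 acyl shift time to erode the enantiomeric purity.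
- Fallback: this sets out from 6. Phenol-selective isobutyrylation under the conditions of step 5 gives 5-formyl-2-(1,2,3-trihydroxypropan-2-yl)phenyl 2-methylpropanoate F1. A Cu(II)–bis(oxazoline) complex then binds O8 and one primary oxygen as a five-membered chelate and directs cinnamoyl chloride/Et3N to that oxygen. This is the known desymmetrising acylation of 2-substituted glycerols, and both ligand enantiomers are available, so either sense can be reached. The fallback returns to the route at 9.

**Step 6.**
- What may go wrong: the phosphorane may collapse too slowly. Phosphorus may be partly transferred to the tertiary benzylic O8, followed by loose displacement at C8, which would invert the centre and lower the enantiomeric purity. The cinnamate carbonyl may participate at activated C9 through a symmetric six-membered dioxanylium ion, with the same consequence. The product may also open on acidic silica.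
- Fallback: this sets out from 9 and separates activation from closure. Regioselective tosylation of the primary OH through a catalytic stannylene acetal (TsCl, Bu2SnO cat., Et3N) gives (2R)-2-[4-formyl-2-(2-methylpropanoyloxy)phenyl]-2-hydroxy-3-(4-methylbenzenesulfonyloxy)propyl (E)-3-phenylprop-2-enoate F2. F2 is closed with Cs2CO3 in MeCN at low temperature and returns to the route at 11. O8 is never activated in this sequence, so the configuration is safe. The price is a true alkoxide beside the aryl ester.

**Step 5.**
- What may go wrong: selectivity between phenol and primary OH may be incomplete. Base may induce migration of the cinnamoyl group between the arms, with loss of enantiomeric purity. The new isobutyryl group may shift from O3 to O9, because an alkyl ester is more stable than an aryl ester.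
- Fallback: this sets out from 5, in which both primary oxygens are still tied up, so only the phenol can react. Isobutyrylation gives 5-(1,3-dioxolan-2-yl)-2-(5-hydroxy-2,2-dimethyl-1,3-dioxan-5-yl)phenyl 2-methylpropanoate F3. Aqueous acid as in step 3 gives triol F1, and the lipase step with 7 is then run on F1. The fallback returns to the route at 9, and no base touches the stereodefined monoester.

**Step 2.**
- What may go wrong: the basic aryllithium may enolise ketone 3 instead of adding to it. The sparingly soluble dianion may also react poorly.
- Fallback: this sets out from 2 (through 4) and brings in the C3 unit at the diester oxidation level, with a non-enolisable and far more electrophilic ketone. Addition to diethyl oxomalonate gives diethyl 2-[4-(1,3-dioxolan-2-yl)-2-hydroxyphenyl]-2-hydroxypropanedioate F4. LiAlH4 reduction gives 2-[4-(1,3-dioxolan-2-yl)-2-hydroxyphenyl]propane-1,2,3-triol F5. Acid hydrolysis as in step 3 returns to the route at 6.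

## Further compounds

F1 | step 4 | 5-formyl-2-(1,2,3-trihydroxypropan-2-yl)phenyl 2-methylpropanoate | CC(C)C(=O)Oc1cc(C=O)ccc1C(O)(CO)CO
F2 | step 6 | (2R)-2-[4-formyl-2-(2-methylpropanoyloxy)phenyl]-2-hydroxy-3-(4-methylbenzenesulfonyloxy)propyl (E)-3-phenylprop-2-enoate | CC(C)C(=O)Oc1cc(C=O)ccc1[C@@](O)(COC(=O)/C=C/c2ccccc2)COS(=O)(=O)c2ccc(C)cc2
F3 | step 5 | 5-(1,3-dioxolan-2-yl)-2-(5-hydroxy-2,2-dimethyl-1,3-dioxan-5-yl)phenyl 2-methylpropanoate | CC(C)C(=O)Oc1cc(C2OCCO2)ccc1C1(O)COC(C)(C)OC1
F4 | step 2 | diethyl 2-[4-(1,3-dioxolan-2-yl)-2-hydroxyphenyl]-2-hydroxypropanedioate | CCOC(=O)C(O)(C(=O)OCC)c1ccc(C2OCCO2)cc1O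
F5 | step 2 | 2-[4-(1,3-dioxolan-2-yl)-2-hydroxyphenyl]propane-1,2,3-triol | Oc1cc(C2OCCO2)ccc1C(O)(CO)CO
A1 | alternative 1 | 5-formyl-2-(3-hydroxyprop-1-en-2-yl)phenyl 2-methylpropanoate | CC(C)C(=O)Oc1cc(C=O)ccc1C(=C)CO
A2 | alternative 1 | 5-formyl-2-[(2R)-2-(hydroxymethyl)oxiran-2-yl]phenyl 2-methylpropanoate | CC(C)C(=O)Oc1cc(C=O)ccc1[C@@]1(CO)CO1
A3 | alternative 2 | 5-formyl-2-(3-hydroxyoxetan-3-yl)phenyl 2-methylpropanoate | CC(C)C(=O)Oc1cc(C=O)ccc1C1(O)COC1
A4 | alternative 2 | 2-[(2R)-1-bromo-2,3-dihydroxypropan-2-yl]-5-formylphenyl 2-methylpropanoate | CC(C)C(=O)Oc1cc(C=O)ccc1[C@@](O)(CO)CBr
A5 | alternative 3 | 2-[4-formyl-2-(2-methylpropanoyloxy)phenyl]-2-oxoethyl (E)-3-phenylprop-2-enoate | CC(C)C(=O)Oc1cc(C=O)ccc1C(=O)COC(=O)/C=C/c2ccccc2
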